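## Retrosynthetic overview

1. Target 30 ⇐ late esters: 7‑OAc and 6‑O‑angelate come from the 6α‑hydroxy‑7‑ketone 24 (C6–OH by α‑face enolate hydroxylation, C7–OH by α‑face hydride delivery); the tertiary 8α‑OH is carried as a triethylsilyl ether.
2. (12E)‑Diene ⇐ methylenation of enal 21 ⇐ enoate 19 ⇐ key C12–C13 bond: intermolecular aldol addition of the lithium enolate of ethyl propanoate (fragment 2: C13, C14, C16) to keto aldehyde 14 (fragment 1), then E1cB dehydration.
3. 14 ⇐ Δ7‑alkene 9 by α‑face dihydroxylation (sets C8), oxidation at C7, silylation, debenzylation and oxidation at C12.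
4. 9 ⇐ regiodefined enol triflate/methyl coupling of the 17‑nor‑8‑ketone 6 ⇐ (+)‑sclareolide 1 (reduction, benzylation, dehydration, ozonolysis).
5. Rings: no carbocycle is built; ring A and ring B (trans‑decalin with C5, C9, C10 set) are bought in 1, and only its lactone ring is opened (step 1).

Assumption: labdane numbering is used in all names (C17 = methyl on C8; C20 = β‑methyl on C10; side chain C11–C16 on C9; every compound keeps 5α‑H, 9α‑H, 10β‑CH3). The target is read as (12E)‑7β‑acetoxy‑8α‑hydroxylabda‑12,14‑dien‑6α‑yl (Z)‑2‑methylbut‑2‑enoate (angelate).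

## Route

Step 1
Reactants: 1 (+)-sclareolide
Product: 2 13,14,15,16-tetranorlabdane-8α,12-diol
Conditions: LiAlH4, THF, 0 °C → rt
Reagents that add atoms: none
Why: Hydride reduction of the γ‑lactone gives the diol and leaves C5, C8, C9 and C10 untouched.

Step 2
Reactants: 2 13,14,15,16-tetranorlabdane-8α,12-diol
Product: 3 12-benzyloxy-13,14,15,16-tetranorlabdan-8α-ol
Conditions: NaH (1.1 equiv), BnBr, Bu4NI (cat.), THF/DMF, 0 °C → rt
Reagents that add atoms: benzyl bromide, BrCc1ccccc1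
Why: Williamson etherification takes only the primary alkoxide, because the hindered tertiary C8 hydroxyl does not alkylate.

Step 3
Reactants: 3 12-benzyloxy-13,14,15,16-tetranorlabdan-8α-ol
Product: 4 12-benzyloxy-13,14,15,16-tetranorlabd-8(17)-ene
Conditions: SOCl2, pyridine, CH2Cl2, −78 °C
Reagents that add atoms: none
Why: E2 dehydration through the chlorosulfite favours the exocyclic alkene, because the equatorial C8–O bond has only the C17 methyl hydrogens antiperiplanar (the minor Δ7 isomer is removed after step 4).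

Step 4
Reactants: 4 12-benzyloxy-13,14,15,16-tetranorlabd-8(17)-ene
Product: 6 12-benzyloxy-13,14,15,16,17-pentanorlabdan-8-one, via secondary ozonide 5 (not isolated)
Conditions: O3, CH2Cl2, −78 °C (Sudan Red 7B end point); then Me2S, −78 °C → rt
Reagents that add atoms: ozone, [O-][O+]=O
Why: Ozonolysis with reductive work‑up cleaves the 1,1‑disubstituted alkene to the C8 ketone, and C9 keeps its equatorial side chain.

Step 5
Reactants: 6 12-benzyloxy-13,14,15,16,17-pentanorlabdan-8-one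
Product: 8 12-benzyloxy-13,14,15,16,17-pentanorlabd-7-en-8-yl trifluoromethanesulfonate, via lithium enolate 7 (not isolated)
Conditions: LiN(SiMe3)2, THF, −78 °C; then PhNTf2, −78 → 0 °C
Reagents that add atoms: N-phenylbis(trifluoromethanesulfonimide), O=S(=O)(C(F)(F)F)N(c1ccccc1)S(=O)(=O)C(F)(F)F
Why: Kinetic enolisation takes the C7 methylene and not the hindered C9 methine, so O‑sulfonylation gives only the Δ7 enol triflate.

Step 6
Reactants: 8 12-benzyloxy-13,14,15,16,17-pentanorlabd-7-en-8-yl trifluoromethanesulfonate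
Product: 9 12-benzyloxy-13,14,15,16-tetranorlabd-7-ene
Conditions: MeMgBr, Fe(acac)3 (5 mol %), THF/NMP, −30 → 0 °C
Reagents that add atoms: methylmagnesium bromide, C[Mg]Br
Why: Iron‑catalysed Kumada‑type cross‑coupling of the alkenyl triflate installs the C17 methyl with the double bond fixed at C7–C8, which direct dehydration of 3 does not achieve cleanly.

Step 7
Reactants: 9 12-benzyloxy-13,14,15,16-tetranorlabd-7-ene
Product: 10 12-benzyloxy-13,14,15,16-tetranorlabdane-7α,8α-diol
Conditions: OsO4 (5 mol %), NMO, acetone/H2O, rt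
Reagents that add atoms: osmium tetroxide, O=[Os](=O)(=O)=O; N-methylmorpholine N-oxide, C[N+]1([O-])CCOCC1; water, O
Why: Upjohn syn‑dihydroxylation occurs on the α face, opposite the axial C10 methyl, which sets C8 as 8α‑OH/8β‑CH3 as in the target.

Step 8
Reactants: 10 12-benzyloxy-13,14,15,16-tetranorlabdane-7α,8α-diol
Product: 11 12-benzyloxy-8α-hydroxy-13,14,15,16-tetranorlabdan-7-one
Conditions: IBX, DMSO, rt
Reagents that add atoms: none
Why: IBX oxidation converts the secondary C7 alcohol of the 1,2‑diol into the α‑hydroxy ketone without C–C cleavage, and the tertiary C8 carbinol cannot react.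

Step 9
Reactants: 11 12-benzyloxy-8α-hydroxy-13,14,15,16-tetranorlabdan-7-one
Product: 12 12-benzyloxy-8α-(triethylsilyloxy)-13,14,15,16-tetranorlabdan-7-one
Conditions: Et3SiOTf, 2,6-lutidine, CH2Cl2, −78 → 0 °C
Reagents that add atoms: triethylsilyl trifluoromethanesulfonate, CC[Si](CC)(CC)OS(=O)(=O)C(F)(F)F
Why: Silyl triflate silylation caps the tertiary α‑ketol hydroxyl, which blocks α‑ketol rearrangement under base and later oxa‑Michael closure onto the unsaturated side chain.

Step 10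
Reactants: 12 12-benzyloxy-8α-(triethylsilyloxy)-13,14,15,16-tetranorlabdan-7-one
Product: 13 12-hydroxy-8α-(triethylsilyloxy)-13,14,15,16-tetranorlabdan-7-one
Conditions: H2 (1 atm), Pd/C (10 wt % Pd on carbon), EtOAc, rt
Reagents that add atoms: none
Why: Catalytic hydrogenolysis removes only the benzyl ether, since the hindered ketone and the silyl ether are inert.

Step 11
Reactants: 13 12-hydroxy-8α-(triethylsilyloxy)-13,14,15,16-tetranorlabdan-7-one
Product: 14 7-oxo-8α-(triethylsilyloxy)-13,14,15,16-tetranorlabdan-12-al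
Conditions: Dess–Martin periodinane, CH2Cl2, 0 °C → rt
Reagents that add atoms: none
Why: Dess–Martin oxidation stops cleanly at the aldehyde, which has no α‑stereocentre to lose.

Step 12
Reactants: 14 7-oxo-8α-(triethylsilyloxy)-13,14,15,16-tetranorlabdan-12-al; 15 ethyl propanoate
Product: 17 ethyl 12-hydroxy-7-oxo-8α-(triethylsilyloxy)-15-norlabdan-14-oate (C12/C13 diastereomer mixture), via lithium ester enolate 16 (not isolated)
Conditions: 15, LiN(iPr)2, THF, −78 °C; then 14, −78 °C, 30 min; AcOH, −78 °C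
Reagents that add atoms: none
Why: Intermolecular aldol addition of the preformed lithium enolate forms the C12–C13 bond at the aldehyde far faster than at the doubly neopentyl C7 ketone, and the two new stereocentres (a mixture) are both erased in step 13.

Step 13
Reactants: 17 ethyl 12-hydroxy-7-oxo-8α-(triethylsilyloxy)-15-norlabdan-14-oate
Product: 19 ethyl (12E)-7-oxo-8α-(triethylsilyloxy)-15-norlabd-12-en-14-oate, via mesylate 18 (not isolated)
Conditions: MsCl, Et3N, CH2Cl2, 0 °C; then DBU, rt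
Reagents that add atoms: none
Why: E1cB elimination of the β‑mesyloxy ester gives the thermodynamically preferred (E)‑2‑methyl‑2‑enoate, with the ester trans to C11.

Step 14
Reactants: 19 ethyl (12E)-7-oxo-8α-(triethylsilyloxy)-15-norlabd-12-en-14-oate
Product: 20 (12E)-8α-(triethylsilyloxy)-15-norlabd-12-ene-7β,14-diol
Conditions: iBu2AlH (4 equiv), CH2Cl2, −78 °C; Rochelle salt work‑up
Reagents that add atoms: none
Why: 1,2‑Reduction of the enoate gives the allylic alcohol; the C7 ketone is reduced too, mainly from the α face to the 7β‑ol, which does not matter because step 15 reoxidises it.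

Step 15
Reactants: 20 (12E)-8α-(triethylsilyloxy)-15-norlabd-12-ene-7β,14-diol
Product: 21 (12E)-7-oxo-8α-(triethylsilyloxy)-15-norlabd-12-en-14-al
Conditions: Dess–Martin periodinane (3 equiv), CH2Cl2, rt
Reagents that add atoms: none
Why: Dess–Martin oxidation converts the allylic alcohol into the (E)‑enal and the C7 carbinol back into the ketone, without touching the double‑bond geometry.

Step 16
Reactants: 21 (12E)-7-oxo-8α-(triethylsilyloxy)-15-norlabd-12-en-14-al
Product: 22 (12E)-8α-(triethylsilyloxy)labda-12,14-dien-7-one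
Conditions: Ph3PCH3Br, KN(SiMe3)2, THF, 0 °C; then 21, −78 → 0 °C
Reagents that add atoms: methyltriphenylphosphonium bromide, C[P+](c1ccccc1)(c1ccccc1)c1ccccc1.[Br-]
Why: Wittig methylenation of the unhindered enal (the flanked C7 ketone does not react) completes the (12E)‑12,14‑diene with the C12=C13 geometry retained.

Step 17
Reactants: 22 (12E)-8α-(triethylsilyloxy)labda-12,14-dien-7-one
Product: 24 (12E)-6α-hydroxy-8α-(triethylsilyloxy)labda-12,14-dien-7-one, via potassium enolate 23 (not isolated)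
Conditions: KN(SiMe3)2, THF, −78 °C; then 2-(phenylsulfonyl)-3-phenyloxaziridine, −78 °C; AcOH, −78 °C
Reagents that add atoms: 2-(phenylsulfonyl)-3-phenyloxaziridine, O=S(=O)(c1ccccc1)N1OC1c1ccccc1
Why: Davis enolate hydroxylation can only occur at C6, and the oxaziridine approaches the α face away from the axial C4β and C10 methyls to give the equatorial 6α‑alcohol while leaving the diene alone.

Step 18
Reactants: 24 (12E)-6α-hydroxy-8α-(triethylsilyloxy)labda-12,14-dien-7-one; 25 angelic acid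
Product: 27 (12E)-7-oxo-8α-(triethylsilyloxy)labda-12,14-dien-6α-yl angelate, via mixed anhydride 26 (not isolated)
Conditions: 25, 2,4,6-trichlorobenzoyl chloride, Et3N (1 equiv each), toluene, rt; then 24, 80 °C
Reagents that add atoms: none
Why: Yamaguchi‑type esterification through the preformed mixed anhydride acylates the secondary C6 hydroxyl under near‑neutral conditions, so the (Z)‑angeloyl group does not isomerise and C6 keeps its configuration.

Step 19
Reactants: 27 (12E)-7-oxo-8α-(triethylsilyloxy)labda-12,14-dien-6α-yl angelate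
Product: 28 (12E)-7β-hydroxy-8α-(triethylsilyloxy)labda-12,14-dien-6α-yl angelate
Conditions: NaBH4, CeCl3·7H2O, MeOH/THF, −40 → 0 °C
Reagents that add atoms: none
Why: In this Luche‑type reduction hydride adds axially from the α face (the β face is shielded by the axial 8β‑methyl) to give the equatorial 7β‑alcohol, while the esters are inert and the low temperature suppresses 6→7 acyl migration.

Step 20
Reactants: 28 (12E)-7β-hydroxy-8α-(triethylsilyloxy)labda-12,14-dien-6α-yl angelate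
Product: 29 (12E)-7β-acetoxy-8α-(triethylsilyloxy)labda-12,14-dien-6α-yl angelate
Conditions: Ac2O, DMAP (cat.), pyridine, rt
Reagents that add atoms: acetic anhydride, CC(=O)OC(C)=O
Why: DMAP‑catalysed acetylation esterifies the only free hydroxyl with retention at C7.

Step 21
Reactants: 29 (12E)-7β-acetoxy-8α-(triethylsilyloxy)labda-12,14-dien-6α-yl angelate
Product: 30 (12E)-7β-acetoxy-8α-hydroxylabda-12,14-dien-6α-yl angelate (target)
Conditions: HF·pyridine, pyridine, THF, 0 °C → rt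
Reagents that add atoms: none
Why: Pyridine‑buffered fluoride desilylation frees the tertiary 8α‑hydroxyl without acid strong enough to cyclise it onto the diene or to move the esters.

## Compound list

1 | (+)-sclareolide [(3aR,5aS,9aS,9bR)-3a,6,6,9a-tetramethyldecahydronaphtho[2,1-b]furan-2(1H)-one] | O=C1C[C@H]2[C@](C)(O1)CC[C@H]3C(C)(C)CCC[C@@]32C | starting material
2 | 13,14,15,16-tetranorlabdane-8α,12-diol | OCC[C@H]1[C@](C)(O)CC[C@H]2C(C)(C)CCC[C@@]21C | intermediate
3 | 12-benzyloxy-13,14,15,16-tetranorlabdan-8α-ol | c1ccccc1COCC[C@H]1[C@](C)(O)CC[C@H]2C(C)(C)CCC[C@@]21C | intermediate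
4 | 12-benzyloxy-13,14,15,16-tetranorlabd-8(17)-ene | c1ccccc1COCC[C@H]1C(=C)CC[C@H]2C(C)(C)CCC[C@@]21C | intermediate
5 | secondary ozonide of 4 (spiro-1,2,4-trioxolane at C8, not isolated) | c1ccccc1COCC[C@H]1C3(OCOO3)CC[C@H]2C(C)(C)CCC[C@@]21C | intermediate
6 | 12-benzyloxy-13,14,15,16,17-pentanorlabdan-8-one | c1ccccc1COCC[C@H]1C(=O)CC[C@H]2C(C)(C)CCC[C@@]21C | intermediate
7 | lithium Δ7-enolate of 6 (not isolated) | c1ccccc1COCC[C@H]1C([O-])=CC[C@H]2C(C)(C)CCC[C@@]21C.[Li+] | intermediate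
8 | 12-benzyloxy-13,14,15,16,17-pentanorlabd-7-en-8-yl trifluoromethanesulfonate | c1ccccc1COCC[C@H]1C(OS(=O)(=O)C(F)(F)F)=CC[C@H]2C(C)(C)CCC[C@@]21C | intermediate
9 | 12-benzyloxy-13,14,15,16-tetranorlabd-7-ene | c1ccccc1COCC[C@H]1C(C)=CC[C@H]2C(C)(C)CCC[C@@]21C | intermediate
10 | 12-benzyloxy-13,14,15,16-tetranorlabdane-7α,8α-diol | c1ccccc1COCC[C@H]1[C@](C)(O)[C@H](O)C[C@H]2C(C)(C)CCC[C@@]21C | intermediate
11 | 12-benzyloxy-8α-hydroxy-13,14,15,16-tetranorlabdan-7-one | c1ccccc1COCC[C@H]1[C@](C)(O)C(=O)C[C@H]2C(C)(C)CCC[C@@]21C | intermediate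
12 | 12-benzyloxy-8α-(triethylsilyloxy)-13,14,15,16-tetranorlabdan-7-one | c1ccccc1COCC[C@H]1[C@](C)(O[Si](CC)(CC)CC)C(=O)C[C@H]2C(C)(C)CCC[C@@]21C | intermediate
13 | 12-hydroxy-8α-(triethylsilyloxy)-13,14,15,16-tetranorlabdan-7-one | OCC[C@H]1[C@](C)(O[Si](CC)(CC)CC)C(=O)C[C@H]2C(C)(C)CCC[C@@]21C | intermediate
14 | 7-oxo-8α-(triethylsilyloxy)-13,14,15,16-tetranorlabdan-12-al | O=CC[C@H]1[C@](C)(O[Si](CC)(CC)CC)C(=O)C[C@H]2C(C)(C)CCC[C@@]21C | intermediate
15 | ethyl propanoate | CCOC(=O)CC | starting material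
16 | lithium enolate of ethyl propanoate (not isolated) | CC=C([O-])OCC.[Li+] | intermediate
17 | ethyl 12-hydroxy-7-oxo-8α-(triethylsilyloxy)-15-norlabdan-14-oate (mixture at C12 and C13) | CCOC(=O)C(C)C(O)C[C@H]1[C@](C)(O[Si](CC)(CC)CC)C(=O)C[C@H]2C(C)(C)CCC[C@@]21C | intermediate
18 | 12-methanesulfonate of 17 (not isolated) | CCOC(=O)C(C)C(OS(C)(=O)=O)C[C@H]1[C@](C)(O[Si](CC)(CC)CC)C(=O)C[C@H]2C(C)(C)CCC[C@@]21C | intermediate
19 | ethyl (12E)-7-oxo-8α-(triethylsilyloxy)-15-norlabd-12-en-14-oate | CCOC(=O)/C(C)=C/C[C@H]1[C@](C)(O[Si](CC)(CC)CC)C(=O)C[C@H]2C(C)(C)CCC[C@@]21C | intermediate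
20 | (12E)-8α-(triethylsilyloxy)-15-norlabd-12-ene-7β,14-diol (major C7 epimer) | OC/C(C)=C/C[C@H]1[C@](C)(O[Si](CC)(CC)CC)[C@@H](O)C[C@H]2C(C)(C)CCC[C@@]21C | intermediate
21 | (12E)-7-oxo-8α-(triethylsilyloxy)-15-norlabd-12-en-14-al | O=C/C(C)=C/C[C@H]1[C@](C)(O[Si](CC)(CC)CC)C(=O)C[C@H]2C(C)(C)CCC[C@@]21C | intermediate
22 | (12E)-8α-(triethylsilyloxy)labda-12,14-dien-7-one | C=C/C(C)=C/C[C@H]1[C@](C)(O[Si](CC)(CC)CC)C(=O)C[C@H]2C(C)(C)CCC[C@@]21C | intermediate
23 | potassium Δ6-enolate of 22 (not isolated) | C=C/C(C)=C/C[C@H]1[C@](C)(O[Si](CC)(CC)CC)C([O-])=C[C@H]2C(C)(C)CCC[C@@]21C.[K+] | intermediate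
24 | (12E)-6α-hydroxy-8α-(triethylsilyloxy)labda-12,14-dien-7-one | C=C/C(C)=C/C[C@H]1[C@](C)(O[Si](CC)(CC)CC)C(=O)[C@H](O)[C@H]2C(C)(C)CCC[C@@]21C | intermediate
25 | angelic acid [(Z)-2-methylbut-2-enoic acid] | C/C=C(/C)C(=O)O | starting material
26 | angelic 2,4,6-trichlorobenzoic anhydride (not isolated) | C/C=C(/C)C(=O)OC(=O)c1c(Cl)cc(Cl)cc1Cl | intermediate
27 | (12E)-7-oxo-8α-(triethylsilyloxy)labda-12,14-dien-6α-yl angelate | C=C/C(C)=C/C[C@H]1[C@](C)(O[Si](CC)(CC)CC)C(=O)[C@H](OC(=O)/C(C)=C\C)[C@H]2C(C)(C)CCC[C@@]21C | intermediate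
28 | (12E)-7β-hydroxy-8α-(triethylsilyloxy)labda-12,14-dien-6α-yl angelate | C=C/C(C)=C/C[C@H]1[C@](C)(O[Si](CC)(CC)CC)[C@@H](O)[C@H](OC(=O)/C(C)=C\C)[C@H]2C(C)(C)CCC[C@@]21C | intermediate
29 | (12E)-7β-acetoxy-8α-(triethylsilyloxy)labda-12,14-dien-6α-yl angelate | C=C/C(C)=C/C[C@H]1[C@](C)(O[Si](CC)(CC)CC)[C@@H](OC(C)=O)[C@H](OC(=O)/C(C)=C\C)[C@H]2C(C)(C)CCC[C@@]21C | intermediate
30 | (12E)-7β-acetoxy-8α-hydroxylabda-12,14-dien-6α-yl angelate (CNP0553436.1) | C=C/C(C)=C/C[C@H]1[C@](C)(O)[C@@H](OC(C)=O)[C@H](OC(=O)/C(C)=C\C)[C@H]2C(C)(C)CCC[C@@]21C | target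

## Step count and risks

Total step count: 21. Longest linear sequence: 21 steps (1 → 30); 15 and 25 are bought.

The three steps most likely to fail:

Step 17 (enolate hydroxylation at C6). The risks are incomplete conversion, over‑oxidation, or addition of the enolate to the sulfonimine by‑product. The fallback sets out from 22 and comes back at 24. Ketone 22 is converted with Me3SiOTf and Et3N (CH2Cl2, 0 °C) into the trimethylsilyl enol ether F1. Dimethyldioxirane (1.05 equiv, acetone, −78 °C) epoxidises this electron‑rich enol ether on the α face much faster than the diene, and the silyloxy epoxide rearranges to the 6α‑(trimethylsilyloxy) ketone F2 (Rubottom oxidation). Bu4NF buffered with AcOH (THF, −20 °C) then removes the secondary trimethylsilyl group and gives 24, with the tertiary triethylsilyl ether left in place.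

Step 18 (angeloylation). The risks are Z→E isomerisation to the tiglate and slow acylation of the hindered C6 hydroxyl. The fallback sets out from 24 and comes back at 29. Alcohol 24 is esterified with 2‑[bis(2,2,2‑trifluoroethoxy)phosphoryl]propanoic acid (EDC·HCl, DMAP, CH2Cl2) to give the phosphonopropanoate F3. The C7 ketone is reduced as in step 19 (NaBH4, CeCl3·7H2O, MeOH/THF) to the 7β‑alcohol F4, which is acetylated (Ac2O, DMAP, pyridine) to the acetate F5. A Still–Gennari olefination of F5 with acetaldehyde (KN(SiMe3)2, 18‑crown‑6, THF, −78 °C) then builds the (Z)‑2‑methylbut‑2‑enoate on the molecule and delivers 29. The olefination is run only after the C7 ketone is gone, so the phosphonate anion cannot attack C7.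

Step 19 (C7 reduction next to the angelate). The risks are partial 6→7 angeloyl migration and incomplete face selectivity. The fallback sets out from 24 and comes back at 30. Alcohol 24 is silylated (Et3SiOTf, 2,6‑lutidine) to the 6α,8α‑bis(triethylsilyl) ether F6, which carries no migrating acyl group. Reduction (NaBH4, MeOH/THF) gives the 7β‑alcohol F7 and acetylation (Ac2O, DMAP, pyridine) gives the 7β‑acetate F8. HF·pyridine in THF/pyridine removes both silyl groups to give the 6α,8α‑diol monoacetate F9. Its only acylable (secondary) hydroxyl at C6 is then esterified with mixed anhydride 26 (toluene, 80 °C) to give 30 directly.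

## Further compounds

F1 | step 17 | (12E)-7-(trimethylsilyloxy)-8α-(triethylsilyloxy)labda-6,12,14-triene | C=C/C(C)=C/C[C@H]1[C@](C)(O[Si](CC)(CC)CC)C(O[Si](C)(C)C)=C[C@H]2C(C)(C)CCC[C@@]21C
F2 | step 17 | (12E)-6α-(trimethylsilyloxy)-8α-(triethylsilyloxy)labda-12,14-dien-7-one | C=C/C(C)=C/C[C@H]1[C@](C)(O[Si](CC)(CC)CC)C(=O)[C@H](O[Si](C)(C)C)[C@H]2C(C)(C)CCC[C@@]21C
F3 | step 18 | (12E)-7-oxo-8α-(triethylsilyloxy)labda-12,14-dien-6α-yl 2-[bis(2,2,2-trifluoroethoxy)phosphoryl]propanoate | C=C/C(C)=C/C[C@H]1[C@](C)(O[Si](CC)(CC)CC)C(=O)[C@H](OC(=O)C(C)P(=O)(OCC(F)(F)F)OCC(F)(F)F)[C@H]2C(C)(C)CCC[C@@]21C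
F4 | step 18 | (12E)-7β-hydroxy-8α-(triethylsilyloxy)labda-12,14-dien-6α-yl 2-[bis(2,2,2-trifluoroethoxy)phosphoryl]propanoate | C=C/C(C)=C/C[C@H]1[C@](C)(O[Si](CC)(CC)CC)[C@@H](O)[C@H](OC(=O)C(C)P(=O)(OCC(F)(F)F)OCC(F)(F)F)[C@H]2C(C)(C)CCC[C@@]21C
F5 | step 18 | (12E)-7β-acetoxy-8α-(triethylsilyloxy)labda-12,14-dien-6α-yl 2-[bis(2,2,2-trifluoroethoxy)phosphoryl]propanoate | C=C/C(C)=C/C[C@H]1[C@](C)(O[Si](CC)(CC)CC)[C@@H](OC(C)=O)[C@H](OC(=O)C(C)P(=O)(OCC(F)(F)F)OCC(F)(F)F)[C@H]2C(C)(C)CCC[C@@]21C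
F6 | step 19 | (12E)-6α,8α-bis(triethylsilyloxy)labda-12,14-dien-7-one | C=C/C(C)=C/C[C@H]1[C@](C)(O[Si](CC)(CC)CC)C(=O)[C@H](O[Si](CC)(CC)CC)[C@H]2C(C)(C)CCC[C@@]21C
F7 | step 19 | (12E)-6α,8α-bis(triethylsilyloxy)labda-12,14-dien-7β-ol | C=C/C(C)=C/C[C@H]1[C@](C)(O[Si](CC)(CC)CC)[C@@H](O)[C@H](O[Si](CC)(CC)CC)[C@H]2C(C)(C)CCC[C@@]21C
F8 | step 19 | (12E)-6α,8α-bis(triethylsilyloxy)labda-12,14-dien-7β-yl acetate | C=C/C(C)=C/C[C@H]1[C@](C)(O[Si](CC)(CC)CC)[C@@H](OC(C)=O)[C@H](O[Si](CC)(CC)CC)[C@H]2C(C)(C)CCC[C@@]21C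
F9 | step 19 | (12E)-6α,8α-dihydroxylabda-12,14-dien-7β-yl acetate | C=C/C(C)=C/C[C@H]1[C@](C)(O)[C@@H](OC(C)=O)[C@H](O)[C@H]2C(C)(C)CCC[C@@]21C
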